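**Retrosynthetic overview**
1. Target ⇐ fluoride cleavage of a 7-O-SEM ether; the 5-OH ⇐ the C5–H bond of a 5-unsubstituted flavone, by carbonyl-directed C–H borylation/oxidation (the new step; it makes the C5–O bond last).
2. 3-O-prenyl ⇐ flavonol 3-OH + prenyl bromide; ring C ⇐ Algar–Flynn–Oyamada oxidative cyclisation of a 2'-hydroxychalcone with no 6'-substituent.
3. Chalcone ⇐ Claisen–Schmidt condensation of the ring A acetophenone with 4-(prenyloxy)benzaldehyde (ring B).
4. Ring A piece ⇐ 2-methoxyresorcinol (C-acetylation, then 4-O-SEM); ring B piece ⇐ 4-hydroxybenzaldehyde + prenyl bromide.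
5. Ring order: rings A and B are bought as benzenes; ring C is the only ring built (step 5); the C5 oxygen of ring A is added after the tricycle is complete.

Assumption: the target has no stereocentre and is achiral, so no enantiocontrol is needed; the only stereo-element on the way is the E double bond of the chalcone.

Abbreviations: prenyl = 3-methylbut-2-en-1-yl; SEM = 2-(trimethylsilyl)ethoxymethyl (CH2OCH2CH2SiMe3); Bpin = 4,4,5,5-tetramethyl-1,3,2-dioxaborolan-2-yl; TIPS = triisopropylsilyl.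

**Route**

Step 1
Reactants: 1 2-methoxybenzene-1,3-diol (2-methoxyresorcinol)
Product: 2 1-(2,4-dihydroxy-3-methoxyphenyl)ethan-1-one
Conditions: AcOH, ZnCl2 (1.5 equiv), 130 °C; then dilute HCl
Reagents that add atoms: acetic acid, CC(=O)O
Why: Nencki-type Friedel–Crafts C-acetylation; C4 (equivalent to C6) is ortho to one hydroxyl and para to the other, so it is the only strongly activated site, and the first acyl group deactivates the ring against a second acylation.

Step 2
Reactants: 2 1-(2,4-dihydroxy-3-methoxyphenyl)ethan-1-one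
Product: 3 1-[2-hydroxy-3-methoxy-4-(SEM-oxy)phenyl]ethan-1-one
Conditions: SEMCl (1.1 equiv), K2CO3 (1.5 equiv), acetone, 0 °C to rt
Reagents that add atoms: 2-(trimethylsilyl)ethoxymethyl chloride (SEMCl), C[Si](C)(C)CCOCCl
Why: Williamson-type O-alkylation with a chloromethyl ether; the 2-OH is hydrogen-bonded to the ketone and flanked by OMe, so only the 4-OH reacts.

Step 3
Reactants: 4 4-hydroxybenzaldehyde
Product: 5 4-(prenyloxy)benzaldehyde
Conditions: prenyl bromide (1.2 equiv), K2CO3 (1.5 equiv), acetone, reflux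
Reagents that add atoms: prenyl bromide (1-bromo-3-methylbut-2-ene), CC(C)=CCBr
Why: Williamson ether synthesis, SN2 attack of the phenoxide on the primary allylic bromide.

Step 4
Reactants: 3 1-[2-hydroxy-3-methoxy-4-(SEM-oxy)phenyl]ethan-1-one; 5 4-(prenyloxy)benzaldehyde
Product: 6 (E)-1-[2-hydroxy-3-methoxy-4-(SEM-oxy)phenyl]-3-[4-(prenyloxy)phenyl]prop-2-en-1-one
Conditions: KOH (50% aq., as base), EtOH, rt, 36 h; neutral work-up
Reagents that add atoms: none
Why: Claisen–Schmidt (crossed aldol) condensation; the aldehyde cannot enolise, elimination gives the conjugated E-enone as the thermodynamic alkene, and SEM and prenyl ethers are inert to aqueous base.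

Step 5
Reactants: 6 (E)-1-[2-hydroxy-3-methoxy-4-(SEM-oxy)phenyl]-3-[4-(prenyloxy)phenyl]prop-2-en-1-one
Product: 7 3-hydroxy-8-methoxy-2-[4-(prenyloxy)phenyl]-7-(SEM-oxy)-4H-chromen-4-one
Conditions: 30% H2O2, 2 M NaOH, MeOH/THF, 0 °C to rt
Reagents that add atoms: hydrogen peroxide, OO
Why: Algar–Flynn–Oyamada oxidative cyclisation; with no 6'-substituent on the chalcone the six-membered flavonol closure is favoured over aurone formation, and hydroperoxide anion is a nucleophilic oxidant that leaves the isolated prenyl alkene and the SEM acetal alone.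

Step 6
Reactants: 7 3-hydroxy-8-methoxy-2-[4-(prenyloxy)phenyl]-7-(SEM-oxy)-4H-chromen-4-one
Product: 8 8-methoxy-3-(prenyloxy)-2-[4-(prenyloxy)phenyl]-7-(SEM-oxy)-4H-chromen-4-one
Conditions: prenyl bromide (1.3 equiv), K2CO3 (2 equiv), acetone, 50 °C
Reagents that add atoms: prenyl bromide (1-bromo-3-methylbut-2-ene), CC(C)=CCBr
Why: Williamson O-alkylation of the acidic 3-OH, which is the only free hydroxyl in 7.

Step 7
Reactants: 8 8-methoxy-3-(prenyloxy)-2-[4-(prenyloxy)phenyl]-7-(SEM-oxy)-4H-chromen-4-one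
Product: 10 5-hydroxy-8-methoxy-3-(prenyloxy)-2-[4-(prenyloxy)phenyl]-7-(SEM-oxy)-4H-chromen-4-one, via 5-Bpin flavone 9 (not isolated)
Conditions: [Ir(OMe)(cod)]2 (2.5 mol%), P[3,5-(CF3)2C6H3]3 (5 mol%), B2pin2 (1.2 equiv), methylcyclohexane, 90 °C; then THF, 30% H2O2, 1 M Na2CO3, 0 °C
Reagents that add atoms: bis(pinacolato)diboron, CC1(C)OB(OC1(C)C)B1OC(C)(C)C(C)(C)O1 (boron of 9); hydrogen peroxide, OO (5-oxygen of 10)
Why: Proposed new method: the Lewis-basic pyranone carbonyl of the flavone binds a trivalent iridium tris(boryl) species that carries only one electron-poor phosphine and so has two open sites, which holds the metal next to the peri C5–H bond; C–H cleavage through a five-membered iridacycle and C–B reductive elimination give boronate 9, and hydroperoxide anion then converts C–B into C–O at the same carbon (aryl shift from boron to oxygen) to give the chelated 5-OH, while every other aryl C–H is ortho to a substituent and both alkenes are trisubstituted, so undirected borylation and hydroboration should be slow; the closest known reaction type is the ketone- or ester-directed ortho C–H borylation of simple aryl ketones and benzoates with [Ir(OMe)(cod)]2 and a monodentate phosphine or arsine, followed by boronate oxidation, which has not been shown for a chromone carbonyl or for C5 of a flavone.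

Step 8
Reactants: 10 5-hydroxy-8-methoxy-3-(prenyloxy)-2-[4-(prenyloxy)phenyl]-7-(SEM-oxy)-4H-chromen-4-one
Product: 11 5,7-dihydroxy-8-methoxy-3-(prenyloxy)-2-[4-(prenyloxy)phenyl]-4H-chromen-4-one
Conditions: Bu4NF (4 equiv), THF/DMPU (4:1), 60 °C; then AcOH
Reagents that add atoms: none
Why: Fluoride-induced fragmentation of the SEM acetal (attack at silicon, loss of ethene and formaldehyde, release of the 7-phenoxide); the prenyl ethers, the methyl ether and the chromone are inert to fluoride, which is why an acid-labile or hydrogenolysable group was avoided.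

**Compound list**
1 | 2-methoxybenzene-1,3-diol (2-methoxyresorcinol) | COc1c(O)cccc1O | starting material
2 | 1-(2,4-dihydroxy-3-methoxyphenyl)ethan-1-one | CC(=O)c1ccc(O)c(OC)c1O | intermediate
3 | 1-[2-hydroxy-3-methoxy-4-(SEM-oxy)phenyl]ethan-1-one | CC(=O)c1ccc(OCOCC[Si](C)(C)C)c(OC)c1O | intermediate
4 | 4-hydroxybenzaldehyde | O=Cc1ccc(O)cc1 | starting material
5 | 4-(prenyloxy)benzaldehyde | CC(C)=CCOc1ccc(C=O)cc1 | intermediate
6 | (E)-1-[2-hydroxy-3-methoxy-4-(SEM-oxy)phenyl]-3-[4-(prenyloxy)phenyl]prop-2-en-1-one | COc1c(OCOCC[Si](C)(C)C)ccc(C(=O)/C=C/c2ccc(OCC=C(C)C)cc2)c1O | intermediate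
7 | 3-hydroxy-8-methoxy-2-[4-(prenyloxy)phenyl]-7-(SEM-oxy)-4H-chromen-4-one | COc1c(OCOCC[Si](C)(C)C)ccc2c(=O)c(O)c(-c3ccc(OCC=C(C)C)cc3)oc12 | intermediate
8 | 8-methoxy-3-(prenyloxy)-2-[4-(prenyloxy)phenyl]-7-(SEM-oxy)-4H-chromen-4-one | COc1c(OCOCC[Si](C)(C)C)ccc2c(=O)c(OCC=C(C)C)c(-c3ccc(OCC=C(C)C)cc3)oc12 | intermediate
9 | 8-methoxy-5-Bpin-3-(prenyloxy)-2-[4-(prenyloxy)phenyl]-7-(SEM-oxy)-4H-chromen-4-one (boronate formed and consumed in the flask) | COc1c(OCOCC[Si](C)(C)C)cc(B3OC(C)(C)C(C)(C)O3)c2c(=O)c(OCC=C(C)C)c(-c4ccc(OCC=C(C)C)cc4)oc12 | intermediate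
10 | 5-hydroxy-8-methoxy-3-(prenyloxy)-2-[4-(prenyloxy)phenyl]-7-(SEM-oxy)-4H-chromen-4-one | COc1c(OCOCC[Si](C)(C)C)cc(O)c2c(=O)c(OCC=C(C)C)c(-c3ccc(OCC=C(C)C)cc3)oc12 | intermediate
11 | 5,7-dihydroxy-8-methoxy-3-(prenyloxy)-2-[4-(prenyloxy)phenyl]-4H-chromen-4-one (5,7-dihydroxy-8-methoxy-3,4'-diprenyloxyflavone) | COc1c(O)cc(O)c2c(=O)c(OCC=C(C)C)c(-c3ccc(OCC=C(C)C)cc3)oc12 | target

**Totals and risks**

Total step count: 8. Longest linear sequence: 7 steps (steps 1, 2, 4, 5, 6, 7, 8, from 2-methoxyresorcinol); step 3 is a one-step side branch.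

Three steps most likely to fail:

Risk 1, step 7 (the proposed new C5–H borylation/oxidation). The carbonyl may direct too weakly, or the 3-alkoxy/4-carbonyl pair may chelate and block the catalyst. At 90 °C the prenyl alkenes could be hydroborated, or the 3-O-prenyl enol ether could undergo Claisen rearrangement. The 3-alkoxyflavone may also not survive the peroxide stage.

The fallback uses known chemistry only; it sets out from compound 7 and comes back at compound 10. Aqueous CF3CO2H (9:1 with water, rt) strips the SEM and prenyl groups of 7 to give 3,7-dihydroxy-2-(4-hydroxyphenyl)-8-methoxy-4H-chromen-4-one F1. The known carbonyl-directed C5–H hydroxylation of flavones ([RuCl2(p-cymene)]2, PhI(OCOCF3)2, CF3CO2H/(CF3CO)2O, 80 °C, then aqueous NaHCO3) gives 3,5,7-trihydroxy-2-(4-hydroxyphenyl)-8-methoxy-4H-chromen-4-one F2. Ac2O/pyridine gives 2-(4-acetoxyphenyl)-8-methoxy-4-oxo-4H-chromene-3,5,7-triyl triacetate F3. PhSH/imidazole in NMP at 0 °C removes only the most labile 7-acetate to give 2-(4-acetoxyphenyl)-7-hydroxy-8-methoxy-4-oxo-4H-chromene-3,5-diyl diacetate F4. SEMCl/iPr2NEt in CH2Cl2 gives 2-(4-acetoxyphenyl)-8-methoxy-4-oxo-7-(SEM-oxy)-4H-chromene-3,5-diyl diacetate F5. K2CO3/MeOH under N2 removes the three acetates to give 3,5-dihydroxy-2-(4-hydroxyphenyl)-8-methoxy-7-(SEM-oxy)-4H-chromen-4-one F6. Prenyl bromide (2.2 equiv)/K2CO3 in acetone alkylates the 3-OH and 4'-OH and leaves the chelated 5-OH, giving 10, and the route resumes with step 8.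

Risk 2, step 5 (Algar–Flynn–Oyamada). The yield may be low through aurone formation, incomplete oxidation, or peroxide degradation of the flavonol.

The fallback sets out from compound 6 and comes back at compound 7; it closes ring C first and adds the 3-oxygen afterwards. NaOAc in refluxing EtOH isomerises 6 by oxa-Michael addition to racemic 8-methoxy-2-[4-(prenyloxy)phenyl]-7-(SEM-oxy)chroman-4-one F7. 2-Iodoxybenzoic acid in DMSO at 80 °C dehydrogenates it to 8-methoxy-2-[4-(prenyloxy)phenyl]-7-(SEM-oxy)-4H-chromen-4-one F8. C3-lithiation with LiN(iPr)2 in THF at −78 °C, trapping with B(OMe)3 and oxidation with H2O2/AcOH gives flavonol 7, and the route resumes with step 6.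

Risk 3, step 8 (SEM removal). Bu4NF first deprotonates the chelated 5-OH of 10, so loss of the SEM group has to generate a dianion and may stall or need forcing conditions.

The fallback sets out from compound 8 and comes back at compound 11; it moves the SEM cleavage ahead of the C5 oxygenation and ends with a simple Si–O cleavage. Bu4NF (THF/DMPU, 60 °C) on 8, which has no second acidic OH, gives 7-hydroxy-8-methoxy-3-(prenyloxy)-2-[4-(prenyloxy)phenyl]-4H-chromen-4-one F9. iPr3SiCl/imidazole in DMF gives 8-methoxy-3-(prenyloxy)-2-[4-(prenyloxy)phenyl]-7-(TIPS-oxy)-4H-chromen-4-one F10; the bulky silyl group also shields C6. The step 7 protocol gives the boronate 8-methoxy-5-Bpin-3-(prenyloxy)-2-[4-(prenyloxy)phenyl]-7-(TIPS-oxy)-4H-chromen-4-one F11 (not isolated). H2O2 with aqueous NaHCO3 oxidises it to 5-hydroxy-8-methoxy-3-(prenyloxy)-2-[4-(prenyloxy)phenyl]-7-(TIPS-oxy)-4H-chromen-4-one F12. Bu4NF/AcOH in THF at 0 °C then gives the target 11.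

**Further compounds**
F1 | step 7 | 3,7-dihydroxy-2-(4-hydroxyphenyl)-8-methoxy-4H-chromen-4-one | COc1c(O)ccc2c(=O)c(O)c(-c3ccc(O)cc3)oc12
F2 | step 7 | 3,5,7-trihydroxy-2-(4-hydroxyphenyl)-8-methoxy-4H-chromen-4-one | COc1c(O)cc(O)c2c(=O)c(O)c(-c3ccc(O)cc3)oc12
F3 | step 7 | 2-(4-acetoxyphenyl)-8-methoxy-4-oxo-4H-chromene-3,5,7-triyl triacetate | COc1c(OC(C)=O)cc(OC(C)=O)c2c(=O)c(OC(C)=O)c(-c3ccc(OC(C)=O)cc3)oc12
F4 | step 7 | 2-(4-acetoxyphenyl)-7-hydroxy-8-methoxy-4-oxo-4H-chromene-3,5-diyl diacetate | COc1c(O)cc(OC(C)=O)c2c(=O)c(OC(C)=O)c(-c3ccc(OC(C)=O)cc3)oc12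
F5 | step 7 | 2-(4-acetoxyphenyl)-8-methoxy-4-oxo-7-(SEM-oxy)-4H-chromene-3,5-diyl diacetate | COc1c(OCOCC[Si](C)(C)C)cc(OC(C)=O)c2c(=O)c(OC(C)=O)c(-c3ccc(OC(C)=O)cc3)oc12
F6 | step 7 | 3,5-dihydroxy-2-(4-hydroxyphenyl)-8-methoxy-7-(SEM-oxy)-4H-chromen-4-one | COc1c(OCOCC[Si](C)(C)C)cc(O)c2c(=O)c(O)c(-c3ccc(O)cc3)oc12
F7 | step 5 | racemic 8-methoxy-2-[4-(prenyloxy)phenyl]-7-(SEM-oxy)chroman-4-one | COc1c(OCOCC[Si](C)(C)C)ccc2C(=O)CC(c3ccc(OCC=C(C)C)cc3)Oc12
F8 | step 5 | 8-methoxy-2-[4-(prenyloxy)phenyl]-7-(SEM-oxy)-4H-chromen-4-one | COc1c(OCOCC[Si](C)(C)C)ccc2c(=O)cc(-c3ccc(OCC=C(C)C)cc3)oc12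
F9 | step 8 | 7-hydroxy-8-methoxy-3-(prenyloxy)-2-[4-(prenyloxy)phenyl]-4H-chromen-4-one | COc1c(O)ccc2c(=O)c(OCC=C(C)C)c(-c3ccc(OCC=C(C)C)cc3)oc12
F10 | step 8 | 8-methoxy-3-(prenyloxy)-2-[4-(prenyloxy)phenyl]-7-(TIPS-oxy)-4H-chromen-4-one | COc1c(O[Si](C(C)C)(C(C)C)C(C)C)ccc2c(=O)c(OCC=C(C)C)c(-c3ccc(OCC=C(C)C)cc3)oc12
F11 | step 8 | 8-methoxy-5-Bpin-3-(prenyloxy)-2-[4-(prenyloxy)phenyl]-7-(TIPS-oxy)-4H-chromen-4-one | COc1c(O[Si](C(C)C)(C(C)C)C(C)C)cc(B3OC(C)(C)C(C)(C)O3)c2c(=O)c(OCC=C(C)C)c(-c4ccc(OCC=C(C)C)cc4)oc12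
F12 | step 8 | 5-hydroxy-8-methoxy-3-(prenyloxy)-2-[4-(prenyloxy)phenyl]-7-(TIPS-oxy)-4H-chromen-4-one | COc1c(O[Si](C(C)C)(C(C)C)C(C)C)cc(O)c2c(=O)c(OCC=C(C)C)c(-c3ccc(OCC=C(C)C)cc3)oc12
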